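**Plan**
- Retrosynthetic cuts, in order: the O3–acetyl bond; C12–C13 (butadienyl unit); C9–C11 with C8–O (a cis γ-lactone laid on a C8=C9 alkene); C3–O (allylic position of a C1=C2 alkene); then C3–C4 and C5–C10 together, which opens rings A and B to one achiral chain.
- Enabling feature: C4, C5 and C10 (two of them quaternary) are contiguous in ring A, so with C18 as a formyl group ring A is the Diels–Alder cyclohexene of the (E)-enal C4=C5 and the diene C10=C1–C2=C3, and the tether C6–C7–C8=C9 closes ring B in the same event.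
- Forward: neryl acetate supplies C4–C10 with C17–C19; C1 (CBr4), C20 (Me3Al) and C2–C3 (vinyl bromide) complete the tetraenal; one cycloaddition makes both rings; C11–C12 come from acetic acid and C13–C16 from chloroprene.
- Stereochemistry: a chiral oxazaborolidinium ion sets the absolute sense; alkene geometries and the endo transition state relate C4, C5 and C10; C9 and C8 follow from attack anti to C20 and cis-lactone closure; C3 comes from axial hydride delivery to a ketone.

Key step: step 10

Convention: labdane numbering is used; α is the face of the decalin that carries the angular methyl C20, β the face of H5; C18 is the oxygenated carbon on C4 and C19 its methyl. All bicyclic compounds have 5β-H, 10α-CH3, 4α-CH3 and 4β-CH2O, and from 17 on also 8α-CH3 and 9α-H.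

Assumption: the (R)-configured catalyst is assigned by analogy with 2-methylacrolein, where the (S)-catalyst is taken to direct the diene to the Re face of the α-carbon; the target needs attack on the Si face of C4, and if the sense proved opposite the (S)-catalyst would be used with no other change.

**Route**

Step 1
Reactants: 1 neryl acetate
Product: 2 (2Z,6E)-8-hydroxy-3,7-dimethylocta-2,6-dien-1-yl acetate
Conditions: SeO2 (cat.), t-BuOOH, salicylic acid (cat.), CH2Cl2, 0 °C → rt
Reagents that add atoms: tert-butyl hydroperoxide, CC(C)(C)OO (oxygen, relayed by SeO2)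
Why: Riley allylic hydroxylation, in which the ene reaction and [2,3]-shift of SeO2 take the (E)-methyl of the electron-richer distal alkene because the C2=C3 alkene is deactivated by its allylic acetate, so the (E)-allylic alcohol should result.

Step 2
Reactants: 2 (2Z,6E)-8-hydroxy-3,7-dimethylocta-2,6-dien-1-yl acetate
Product: 3 (2Z,6E)-8-[(tert-butyldimethylsilyl)oxy]-3,7-dimethylocta-2,6-dien-1-yl acetate
Conditions: TBSCl, imidazole, DMF, rt
Reagents that add atoms: tert-butyldimethylsilyl chloride, CC(C)(C)[Si](C)(C)Cl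
Why: Imidazole-mediated silylation of a primary allylic alcohol is routine and leaves the acetate untouched.

Step 3
Reactants: 3 (2Z,6E)-8-[(tert-butyldimethylsilyl)oxy]-3,7-dimethylocta-2,6-dien-1-yl acetate
Product: 4 (2Z,6E)-8-[(tert-butyldimethylsilyl)oxy]-3,7-dimethylocta-2,6-dien-1-ol
Conditions: K2CO3, MeOH, 0 °C → rt
Reagents that add atoms: none
Why: Base-catalysed transesterification with methanol removes the acetate while the silyl ether stays.

Step 4
Reactants: 4 (2Z,6E)-8-[(tert-butyldimethylsilyl)oxy]-3,7-dimethylocta-2,6-dien-1-ol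
Product: 5 (2Z,6E)-8-[(tert-butyldimethylsilyl)oxy]-3,7-dimethylocta-2,6-dienal
Conditions: activated MnO2, CH2Cl2, rt; used at once
Reagents that add atoms: none
Why: MnO2 oxidises allylic alcohols selectively under neutral conditions, which should preserve the Z geometry of the new enal.

Step 5
Reactants: 5 (2Z,6E)-8-[(tert-butyldimethylsilyl)oxy]-3,7-dimethylocta-2,6-dienal
Product: 6 tert-butyl{[(2E,6Z)-9,9-dibromo-2,6-dimethylnona-2,6,8-trien-1-yl]oxy}dimethylsilane
Conditions: CBr4, PPh3, 2,6-lutidine (buffer), CH2Cl2, −20 → 0 °C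
Reagents that add atoms: carbon tetrabromide, BrC(Br)(Br)Br
Why: First half of the Corey–Fuchs sequence, a Wittig reaction of the ylide Ph3P=CBr2 formed in the flask, with the buffer keeping HBr away from the silyl ether and the Z-alkene.

Step 6
Reactants: 6 tert-butyl{[(2E,6Z)-9,9-dibromo-2,6-dimethylnona-2,6,8-trien-1-yl]oxy}dimethylsilane
Product: 8 tert-butyl{[(2E,6Z)-2,6-dimethylnona-2,6-dien-8-yn-1-yl]oxy}dimethylsilane, via lithium acetylide 7 (not isolated)
Conditions: n-BuLi (2.1 equiv), THF, −78 °C; then H2O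
Reagents that add atoms: none
Why: Second half of the Corey–Fuchs sequence, in which bromine–lithium exchange, Fritsch–Buttenberg–Wiechell rearrangement and deprotonation give the acetylide that is protonated on work-up.

Step 7
Reactants: 8 tert-butyl{[(2E,6Z)-2,6-dimethylnona-2,6-dien-8-yn-1-yl]oxy}dimethylsilane; 9 vinyl bromide
Product: 11 tert-butyldimethyl{[(2E,6Z,8E)-2,6,8-trimethylundeca-2,6,8,10-tetraen-1-yl]oxy}silane, via alkenyldimethylalane 10 (not isolated)
Conditions: Me3Al, Cp2ZrCl2 (cat.), CH2Cl2, 0 °C → rt; then ZnCl2, Pd(PPh3)4 (cat.), 9 (1 M in THF), rt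
Reagents that add atoms: trimethylaluminium, C[Al](C)C
Why: Zirconium-catalysed methylalumination adds CH3 and Al syn across the terminal alkyne with CH3 on the inner carbon, and the alkenylalane then couples with vinyl bromide at zerovalent palladium with retention (Negishi coupling), which fixes the E geometry of C10=C1.

Step 8
Reactants: 11 tert-butyldimethyl{[(2E,6Z,8E)-2,6,8-trimethylundeca-2,6,8,10-tetraen-1-yl]oxy}silane
Product: 12 (2E,6Z,8E)-2,6,8-trimethylundeca-2,6,8,10-tetraen-1-ol
Conditions: TBAF, THF, 0 °C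
Reagents that add atoms: none
Why: Fluoride cleaves the Si–O bond (silyl ether deprotection) without touching the triene.

Step 9
Reactants: 12 (2E,6Z,8E)-2,6,8-trimethylundeca-2,6,8,10-tetraen-1-ol
Product: 13 (2E,6Z,8E)-2,6,8-trimethylundeca-2,6,8,10-tetraenal
Conditions: activated MnO2, CH2Cl2, rt; kept cold and used at once
Reagents that add atoms: none
Why: MnO2 oxidation of the primary allylic alcohol gives the (E)-2-methyl enal without acid, base or heat, none of which the Z,E-triene would tolerate.

Step 10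
Reactants: 13 (2E,6Z,8E)-2,6,8-trimethylundeca-2,6,8,10-tetraenal
Product: 14 (1S,4aS,8aS)-1,4a,6-trimethyl-1,2,4a,7,8,8a-hexahydronaphthalene-1-carbaldehyde
Conditions: (R)-3,3-diphenyl-1-(2-methylphenyl)tetrahydro-1H,3H-pyrrolo[1,2-c][1,3,2]oxazaborole (20 mol%), (CF3SO2)2NH (18 mol%), CH2Cl2, −78 → −40 °C
Reagents that add atoms: none
Why: The N-protonated oxazaborolidine binds the formyl oxygen at boron and lowers the enal LUMO, so that the terminal diene C10=C1–C2=C3 adds across C4=C5 in a concerted, asynchronous [4+2] in which C5–C10 leads and C3–C4 follows. The closest known reaction is the intramolecular Diels–Alder reaction of 2,8,10-trienals under achiral and chiral boron Lewis acids, 2-methyl enals included, and thermal versions tolerate a methyl group on the tethered diene terminus. Ring A closes as the six-membered cycloadduct ring, and ring B closes at the same moment as the fused six-membered ring made of the tether C6–C7–C8=C9 and the new C5–C10 bond; the Z geometry of C8=C9 holds C7 and C10 cis as this ring requires, and allylic strain keeps that alkene twisted out of the diene plane and out of the reaction. C4 and C5 are related by the E geometry of the enal (formyl and H5 stay cis), C10 is related to C5 by the E geometry of C10=C1 and the endo-formyl, tether-anti transition state that gives the trans fusion with C20 anti to H5, and the absolute sense comes from the catalyst, which shields the Re face of C4 so that C3 bonds to its Si face. The step needs endo selectivity, one enantioface and reaction of the terminal diene only: the boron-bound formyl group favours the endo array, the catalyst selects the face, the short C5-to-C8 distance excludes the inner diene, and the low temperature suppresses 1,5-hydrogen shifts of the Z-configured triene.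

Step 11
Reactants: 14 (1S,4aS,8aS)-1,4a,6-trimethyl-1,2,4a,7,8,8a-hexahydronaphthalene-1-carbaldehyde
Product: 15 [(1S,4aS,8aS)-1,4a,6-trimethyl-1,2,4a,7,8,8a-hexahydronaphthalen-1-yl]methanol
Conditions: NaBH4, MeOH, 0 °C
Reagents that add atoms: none
Why: Borohydride reduction of the neopentyl aldehyde gives the primary alcohol C18–OH, and no stereocentre can be affected because C4 bears no hydrogen.

Step 12
Reactants: 15 [(1S,4aS,8aS)-1,4a,6-trimethyl-1,2,4a,7,8,8a-hexahydronaphthalen-1-yl]methanol
Product: 16 tert-butyl{[(1S,4aS,8aS)-1,4a,6-trimethyl-1,2,4a,7,8,8a-hexahydronaphthalen-1-yl]methoxy}diphenylsilane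
Conditions: TBDPSCl, imidazole, DMAP (cat.), DMF, rt
Reagents that add atoms: tert-butyldiphenylsilyl chloride, CC(C)(C)[Si](Cl)(c1ccccc1)c1ccccc1
Why: Silylation with the bulky, acid-stable tert-butyldiphenylsilyl group, chosen because it should survive hot acetic acid, SeO2, hydride and Grignard reagents later on.

Step 13
Reactants: 16 tert-butyl{[(1S,4aS,8aS)-1,4a,6-trimethyl-1,2,4a,7,8,8a-hexahydronaphthalen-1-yl]methoxy}diphenylsilane
Product: 17 18-[(tert-butyldiphenylsilyl)oxy]-13,14,15,16-tetranorlabd-1-en-12,8β-olide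
Conditions: Mn(OAc)3·2H2O (2.5 equiv), KOAc, AcOH/Ac2O, 90 °C, argon
Reagents that add atoms: acetic acid (as manganese-bound acetate), CC(=O)O
Why: Oxidative radical lactone annulation with Mn(OAc)3, in which the carboxymethyl radical adds to the less substituted C9 of the trisubstituted, more electron-rich alkene on the face opposite the axial C20 methyl, the tertiary C8 radical is oxidised by a second trivalent manganese and the carboxyl group closes on the same face, which sets C9 and C8 together as the cis-fused γ-lactone.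

Step 14
Reactants: 17 18-[(tert-butyldiphenylsilyl)oxy]-13,14,15,16-tetranorlabd-1-en-12,8β-olide
Product: 18 3β-hydroxy-18-[(tert-butyldiphenylsilyl)oxy]-13,14,15,16-tetranorlabd-1-en-12,8β-olide
Conditions: SeO2, wet 1,4-dioxane, 90 °C
Reagents that add atoms: selenium dioxide, O=[Se]=O
Why: In this Riley oxidation the ene reaction at C1 with transfer of a C3 hydrogen, followed by the [2,3]-shift, can place oxygen only at C3 and return the alkene to C1=C2 because C10 carries no hydrogen; the alcohol is expected on the β face, and its configuration is erased in the next step.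

Step 15
Reactants: 18 3β-hydroxy-18-[(tert-butyldiphenylsilyl)oxy]-13,14,15,16-tetranorlabd-1-en-12,8β-olide
Product: 19 3-oxo-18-[(tert-butyldiphenylsilyl)oxy]-13,14,15,16-tetranorlabd-1-en-12,8β-olide
Conditions: Dess–Martin periodinane, NaHCO3, CH2Cl2, rt
Reagents that add atoms: none
Why: Dess–Martin oxidation of the allylic alcohol gives the enone and gathers both C3 epimers and any enone already formed in step 14 into one compound.

Step 16
Reactants: 19 3-oxo-18-[(tert-butyldiphenylsilyl)oxy]-13,14,15,16-tetranorlabd-1-en-12,8β-olide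
Product: 20 3-oxo-18-[(tert-butyldiphenylsilyl)oxy]-13,14,15,16-tetranorlabdan-12,8β-olide
Conditions: H2 (1 atm), 10% Pd/C, EtOAc, rt
Reagents that add atoms: none
Why: Heterogeneous hydrogenation saturates the disubstituted enone alkene while ketone, lactone and silyl ether are inert under these conditions.

Step 17
Reactants: 20 3-oxo-18-[(tert-butyldiphenylsilyl)oxy]-13,14,15,16-tetranorlabdan-12,8β-olide
Product: 21 18-[(tert-butyldiphenylsilyl)oxy]-13,14,15,16-tetranorlabdane-3α,8β,12-triol
Conditions: LiAlH4, THF, 0 °C → rt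
Reagents that add atoms: none
Why: LiAlH4 reduces the lactone to the 8,12-diol and the C3 ketone in one operation, with hydride adding to C3 along the axial direction on the β face to give the equatorial 3α-alcohol as is usual for 4,4-disubstituted 3-ketones.

Step 18
Reactants: 21 18-[(tert-butyldiphenylsilyl)oxy]-13,14,15,16-tetranorlabdane-3α,8β,12-triol
Product: 22 3α,8β,12-tris[(triethylsilyl)oxy]-18-[(tert-butyldiphenylsilyl)oxy]-13,14,15,16-tetranorlabdane
Conditions: Et3SiOTf, 2,6-lutidine, CH2Cl2, −78 → 0 °C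
Reagents that add atoms: triethylsilyl trifluoromethanesulfonate, CC[Si](CC)(CC)OS(=O)(=O)C(F)(F)F
Why: The silyl triflate silylates even the tertiary C8 hydroxyl, which must be masked because a free 8-hydroxyl would close a tetrahydrofuran onto any leaving group at C12.

Step 19
Reactants: 22 3α,8β,12-tris[(triethylsilyl)oxy]-18-[(tert-butyldiphenylsilyl)oxy]-13,14,15,16-tetranorlabdane
Product: 23 3α,8β-bis[(triethylsilyl)oxy]-18-[(tert-butyldiphenylsilyl)oxy]-13,14,15,16-tetranorlabdan-12-ol
Conditions: pyridinium p-toluenesulfonate (cat.), MeOH/CH2Cl2, 0 °C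
Reagents that add atoms: none
Why: Acid-catalysed methanolysis removes triethylsilyl groups much faster from primary than from hindered secondary or tertiary oxygen, so only C12–OH should be set free at 0 °C.

Step 20
Reactants: 23 3α,8β-bis[(triethylsilyl)oxy]-18-[(tert-butyldiphenylsilyl)oxy]-13,14,15,16-tetranorlabdan-12-ol
Product: 24 12-iodo-3α,8β-bis[(triethylsilyl)oxy]-18-[(tert-butyldiphenylsilyl)oxy]-13,14,15,16-tetranorlabdane
Conditions: I2, PPh3, imidazole, CH2Cl2, 0 °C
Reagents that add atoms: iodine, II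
Why: Appel iodination, an SN2 displacement of the alkoxyphosphonium group by iodide at the unhindered primary carbon, with imidazole buffering the acid.

Step 21
Reactants: 24 12-iodo-3α,8β-bis[(triethylsilyl)oxy]-18-[(tert-butyldiphenylsilyl)oxy]-13,14,15,16-tetranorlabdane; 25 chloroprene
Product: 27 3α,8β-bis[(triethylsilyl)oxy]-18-[(tert-butyldiphenylsilyl)oxy]labda-13(16),14-diene, via buta-1,3-dien-2-ylmagnesium chloride 26 (not isolated)
Conditions: 25, Mg, THF, 50 °C; then 24, Li2CuCl4 (cat.), THF, −20 → 0 °C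
Reagents that add atoms: none
Why: Copper-catalysed cross-coupling of a Grignard reagent with a primary alkyl iodide, in which the 2-butadienyl Grignard reagent from chloroprene delivers C13–C16 as the intact 2-substituted 1,3-diene.

Step 22
Reactants: 27 3α,8β-bis[(triethylsilyl)oxy]-18-[(tert-butyldiphenylsilyl)oxy]labda-13(16),14-diene
Product: 28 18-[(tert-butyldiphenylsilyl)oxy]labda-13(16),14-diene-3α,8β-diol
Conditions: camphorsulfonic acid (cat.), MeOH/CH2Cl2, 0 °C → rt
Reagents that add atoms: none
Why: Mild acid methanolysis cleaves both triethylsilyl ethers while the far more acid-stable tert-butyldiphenylsilyl ether stays on C18.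

Step 23
Reactants: 28 18-[(tert-butyldiphenylsilyl)oxy]labda-13(16),14-diene-3α,8β-diol
Product: 29 3α-acetoxy-18-[(tert-butyldiphenylsilyl)oxy]labda-13(16),14-dien-8β-ol
Conditions: Ac2O, pyridine, DMAP (trace), CH2Cl2, rt
Reagents that add atoms: acetic anhydride, CC(=O)OC(C)=O
Why: Acetylation takes the equatorial secondary C3 alcohol only, because the tertiary C8 alcohol is too hindered to react under these conditions and C18 is still protected.

Step 24
Reactants: 29 3α-acetoxy-18-[(tert-butyldiphenylsilyl)oxy]labda-13(16),14-dien-8β-ol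
Product: 30 (3R,4S,5S,8S,9R,10R)-3-acetoxylabda-13(16),14-diene-8,18-diol
Conditions: HF·pyridine, pyridine, THF, 0 °C → rt
Reagents that add atoms: none
Why: Fluoride-mediated desilylation under buffered, non-basic conditions removes the last silyl group, so the acetate should not migrate from O3 to O18.

**Compound list**

1 | neryl acetate, (2Z)-3,7-dimethylocta-2,6-dien-1-yl acetate | CC(C)=CCC/C(C)=C\COC(C)=O | starting material
2 | (2Z,6E)-8-hydroxy-3,7-dimethylocta-2,6-dien-1-yl acetate | OC/C(C)=C/CC/C(C)=C\COC(C)=O | intermediate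
3 | (2Z,6E)-8-[(tert-butyldimethylsilyl)oxy]-3,7-dimethylocta-2,6-dien-1-yl acetate | CC(C)(C)[Si](C)(C)OC/C(C)=C/CC/C(C)=C\COC(C)=O | intermediate
4 | (2Z,6E)-8-[(tert-butyldimethylsilyl)oxy]-3,7-dimethylocta-2,6-dien-1-ol | CC(C)(C)[Si](C)(C)OC/C(C)=C/CC/C(C)=C\CO | intermediate
5 | (2Z,6E)-8-[(tert-butyldimethylsilyl)oxy]-3,7-dimethylocta-2,6-dienal | CC(C)(C)[Si](C)(C)OC/C(C)=C/CC/C(C)=C\C=O | intermediate
6 | tert-butyl{[(2E,6Z)-9,9-dibromo-2,6-dimethylnona-2,6,8-trien-1-yl]oxy}dimethylsilane | CC(C)(C)[Si](C)(C)OC/C(C)=C/CC/C(C)=C\C=C(Br)Br | intermediate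
7 | lithium acetylide of 8 | CC(C)(C)[Si](C)(C)OC/C(C)=C/CC/C(C)=C\C#C[Li] | intermediate (not isolated)
8 | tert-butyl{[(2E,6Z)-2,6-dimethylnona-2,6-dien-8-yn-1-yl]oxy}dimethylsilane | CC(C)(C)[Si](C)(C)OC/C(C)=C/CC/C(C)=C\C#C | intermediate
9 | vinyl bromide | C=CBr | starting material
10 | (E)-alkenyldimethylalane from syn methylalumination of 8 (CH3 on C10, Al on C1) | CC(C)(C)[Si](C)(C)OC/C(C)=C/CC/C(C)=C\C(C)=C\[Al](C)C | intermediate (not isolated)
11 | tert-butyldimethyl{[(2E,6Z,8E)-2,6,8-trimethylundeca-2,6,8,10-tetraen-1-yl]oxy}silane | CC(C)(C)[Si](C)(C)OC/C(C)=C/CC/C(C)=C\C(C)=C\C=C | intermediate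
12 | (2E,6Z,8E)-2,6,8-trimethylundeca-2,6,8,10-tetraen-1-ol | OC/C(C)=C/CC/C(C)=C\C(C)=C\C=C | intermediate
13 | (2E,6Z,8E)-2,6,8-trimethylundeca-2,6,8,10-tetraenal | O=C/C(C)=C/CC/C(C)=C\C(C)=C\C=C | intermediate
14 | (1S,4aS,8aS)-1,4a,6-trimethyl-1,2,4a,7,8,8a-hexahydronaphthalene-1-carbaldehyde (trans-fused; alkenes C1=C2 and C8=C9; formyl C18 β, C19 and C20 α, H5 β) | CC1=C[C@]2(C)C=CC[C@](C)(C=O)[C@H]2CC1 | intermediate
15 | [(1S,4aS,8aS)-1,4a,6-trimethyl-1,2,4a,7,8,8a-hexahydronaphthalen-1-yl]methanol | CC1=C[C@]2(C)C=CC[C@](C)(CO)[C@H]2CC1 | intermediate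
16 | tert-butyl{[(1S,4aS,8aS)-1,4a,6-trimethyl-1,2,4a,7,8,8a-hexahydronaphthalen-1-yl]methoxy}diphenylsilane | CC1=C[C@]2(C)C=CC[C@](C)(CO[Si](c3ccccc3)(c3ccccc3)C(C)(C)C)[C@H]2CC1 | intermediate
17 | 18-[(tert-butyldiphenylsilyl)oxy]-13,14,15,16-tetranorlabd-1-en-12,8β-olide (cis-fused γ-lactone; C11 on C9 and O on C8 both β) | O=C1C[C@@H]2[C@]3(C)C=CC[C@](C)(CO[Si](c4ccccc4)(c4ccccc4)C(C)(C)C)[C@H]3CC[C@]2(C)O1 | intermediate
18 | 3β-hydroxy-18-[(tert-butyldiphenylsilyl)oxy]-13,14,15,16-tetranorlabd-1-en-12,8β-olide | O=C1C[C@@H]2[C@]3(C)C=C[C@H](O)[C@](C)(CO[Si](c4ccccc4)(c4ccccc4)C(C)(C)C)[C@H]3CC[C@]2(C)O1 | intermediate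
19 | 3-oxo-18-[(tert-butyldiphenylsilyl)oxy]-13,14,15,16-tetranorlabd-1-en-12,8β-olide | O=C1C[C@@H]2[C@]3(C)C=CC(=O)[C@](C)(CO[Si](c4ccccc4)(c4ccccc4)C(C)(C)C)[C@H]3CC[C@]2(C)O1 | intermediate
20 | 3-oxo-18-[(tert-butyldiphenylsilyl)oxy]-13,14,15,16-tetranorlabdan-12,8β-olide | O=C1C[C@@H]2[C@]3(C)CCC(=O)[C@](C)(CO[Si](c4ccccc4)(c4ccccc4)C(C)(C)C)[C@H]3CC[C@]2(C)O1 | intermediate
21 | 18-[(tert-butyldiphenylsilyl)oxy]-13,14,15,16-tetranorlabdane-3α,8β,12-triol | OCC[C@@H]1[C@]2(C)CC[C@@H](O)[C@](C)(CO[Si](c3ccccc3)(c3ccccc3)C(C)(C)C)[C@H]2CC[C@]1(C)O | intermediate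
22 | 3α,8β,12-tris[(triethylsilyl)oxy]-18-[(tert-butyldiphenylsilyl)oxy]-13,14,15,16-tetranorlabdane | CC[Si](CC)(CC)OCC[C@@H]1[C@]2(C)CC[C@@H](O[Si](CC)(CC)CC)[C@](C)(CO[Si](c3ccccc3)(c3ccccc3)C(C)(C)C)[C@H]2CC[C@]1(C)O[Si](CC)(CC)CC | intermediate
23 | 3α,8β-bis[(triethylsilyl)oxy]-18-[(tert-butyldiphenylsilyl)oxy]-13,14,15,16-tetranorlabdan-12-ol | OCC[C@@H]1[C@]2(C)CC[C@@H](O[Si](CC)(CC)CC)[C@](C)(CO[Si](c3ccccc3)(c3ccccc3)C(C)(C)C)[C@H]2CC[C@]1(C)O[Si](CC)(CC)CC | intermediate
24 | 12-iodo-3α,8β-bis[(triethylsilyl)oxy]-18-[(tert-butyldiphenylsilyl)oxy]-13,14,15,16-tetranorlabdane | ICC[C@@H]1[C@]2(C)CC[C@@H](O[Si](CC)(CC)CC)[C@](C)(CO[Si](c3ccccc3)(c3ccccc3)C(C)(C)C)[C@H]2CC[C@]1(C)O[Si](CC)(CC)CC | intermediate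
25 | chloroprene, 2-chlorobuta-1,3-diene | C=CC(Cl)=C | starting material
26 | buta-1,3-dien-2-ylmagnesium chloride | C=CC(=C)[Mg]Cl | intermediate (not isolated)
27 | 3α,8β-bis[(triethylsilyl)oxy]-18-[(tert-butyldiphenylsilyl)oxy]labda-13(16),14-diene | C=CC(=C)CC[C@@H]1[C@]2(C)CC[C@@H](O[Si](CC)(CC)CC)[C@](C)(CO[Si](c3ccccc3)(c3ccccc3)C(C)(C)C)[C@H]2CC[C@]1(C)O[Si](CC)(CC)CC | intermediate
28 | 18-[(tert-butyldiphenylsilyl)oxy]labda-13(16),14-diene-3α,8β-diol | C=CC(=C)CC[C@@H]1[C@]2(C)CC[C@@H](O)[C@](C)(CO[Si](c3ccccc3)(c3ccccc3)C(C)(C)C)[C@H]2CC[C@]1(C)O | intermediate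
29 | 3α-acetoxy-18-[(tert-butyldiphenylsilyl)oxy]labda-13(16),14-dien-8β-ol | C=CC(=C)CC[C@@H]1[C@]2(C)CC[C@@H](OC(C)=O)[C@](C)(CO[Si](c3ccccc3)(c3ccccc3)C(C)(C)C)[C@H]2CC[C@]1(C)O | intermediate
30 | (3R,4S,5S,8S,9R,10R)-3-acetoxylabda-13(16),14-diene-8,18-diol (3α-OAc, 8β-OH, 9α-H, 5β-H, 10α-CH3), CNP0313672.1 | C=CC(=C)CC[C@@H]1[C@]2(C)CC[C@@H](OC(C)=O)[C@](C)(CO)[C@H]2CC[C@]1(C)O | target

**Step count and risks**

Total step count: 24. Longest linear sequence: 24 steps, from 1 to 30; vinyl bromide and chloroprene enter as commercial reagents in steps 7 and 21.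

Steps most likely to fail, riskiest first:

Step 10. The fully substituted diene terminus C10 and the α-methyl group crowd the forming C5–C10 bond, so the chiral catalyst may turn over slowly or discriminate the enal faces poorly. In that case the ring closure would be run from 13 with Me2AlCl (CH2Cl2, −78 → 0 °C), a known promoter of such trienal cycloadditions. This gives 14 as the racemate, that is together with its mirror image ent-14 F1. NaBH4 reduction gives 15 together with ent-15 F2. Acylation with (1S,4R)-camphanic chloride (pyridine, DMAP) gives the camphanate of 15 F3 and the camphanate of ent-15 F4, which are diastereomers and should be separable by chromatography or crystallisation. LiOH in THF/H2O on F3 returns to the route at 15.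

Step 13. The carboxymethyl radical may also add to the ring A alkene, or allylic oxidation may compete, which would give mixtures. The lactone would then be built by ionic and pericyclic steps, setting out from 16. SeO2 (cat.) with t-BuOOH should hydroxylate the ring CH2 next to the trisubstituted alkene, through an ene reaction at C9 on the face anti to C20, to give the 7β-alcohol F5. Eschenmoser–Claisen rearrangement with N,N-dimethylacetamide dimethyl acetal (xylene, 140 °C) transfers the two-carbon unit suprafacially to the β face of C9 and moves the alkene to C7=C8, giving the amide F6. Iodolactonisation (I2, THF/H2O) closes the O–C8 bond on the β face to give the 7α-iodo lactone F7. Bu3SnH with AIBN removes the iodine, and the route is rejoined at 17.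

Step 14. The ene reaction at the hindered C1 may be too slow, or over-oxidation may erode the material. Hydroxylation through 18 would then be given up for hydrogen-atom abstraction at C3: CrO3·3,5-dimethylpyrazole (CH2Cl2, −20 °C) should oxidise the only allylic CH2 of 17 directly to the enone. This rejoins the route at 19 and merges steps 14 and 15 into one. A transposed enone formed by oxygen capture at C1 would be removed by chromatography. This fallback makes no compound outside the list (F0).

**Further compounds**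

F1 | step 10 | ent-14, (1R,4aR,8aR)-1,4a,6-trimethyl-1,2,4a,7,8,8a-hexahydronaphthalene-1-carbaldehyde | CC1=C[C@@]2(C)C=CC[C@@](C)(C=O)[C@@H]2CC1
F2 | step 10 | ent-15, [(1R,4aR,8aR)-1,4a,6-trimethyl-1,2,4a,7,8,8a-hexahydronaphthalen-1-yl]methanol | CC1=C[C@@]2(C)C=CC[C@@](C)(CO)[C@@H]2CC1
F3 | step 10 | (1S,4R)-camphanate of 15 | CC1=C[C@]2(C)C=CC[C@](C)(COC(=O)[C@@]34CC[C@@](C)(C(=O)O3)C4(C)C)[C@H]2CC1
F4 | step 10 | (1S,4R)-camphanate of ent-15 | CC1=C[C@@]2(C)C=CC[C@@](C)(COC(=O)[C@@]34CC[C@@](C)(C(=O)O3)C4(C)C)[C@@H]2CC1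
F5 | step 13 | 7β-hydroxy derivative of 16 (allylic alcohol at C7) | CC1=C[C@]2(C)C=CC[C@](C)(CO[Si](c3ccccc3)(c3ccccc3)C(C)(C)C)[C@H]2C[C@@H]1O
F6 | step 13 | N,N-dimethylamide with C11–C12 on the β face of C9 and alkenes C1=C2 and C7=C8 | CN(C)C(=O)C[C@@H]1[C@]2(C)C=CC[C@](C)(CO[Si](c3ccccc3)(c3ccccc3)C(C)(C)C)[C@H]2CC=C1C
F7 | step 13 | 7α-iodo derivative of 17 | O=C1C[C@@H]2[C@]3(C)C=CC[C@](C)(CO[Si](c4ccccc4)(c4ccccc4)C(C)(C)C)[C@H]3C[C@@H](I)[C@]2(C)O1
F0 | step 14 | none | none
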